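**Retrosynthetic overview**
- Testudinariol A ⇒ two identical oxan-3-one halves + a C4 bis-ylide; a two-directional, alkoxy-directed Z-selective Wittig forms both exocyclic alkenes last.
- Each oxan-3-one ⇒ a 5-cyclopentyl-furfuryl alcohol; late-stage oxidative dearomatisation of the furan (Achmatowicz) with in-flask ionic hydrogenation builds the oxane ring and its stereocentre under control of the cyclopentanol, then the enone C=C is reduced.
- Furyl-cyclopentanol ⇒ (R)-α-furyl aldehyde; a Me2AlCl carbonyl-ene cyclisation forms the cyclopentane and relays the one catalyst-set centre to the other two.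
- α-Furyl aldehyde ⇒ 6-methylhept-5-enal + a furyl(mesityl)iodonium salt (Cu/amine enantioselective α-arylation); the salt comes from methyl 2-furoate, the aldehyde from cross-metathesis.
- Ring order: cyclopentane (ene) → oxane (from the furan) → dimerisation.

Assumption: hex-5-enal, 2-methylbut-2-ene, methyl furan-2-carboxylate, (diacetoxyiodo)mesitylene and butane-1,4-diylbis(triphenylphosphonium) dibromide are taken as catalogue chemicals.

**Step 1**
Reactants: 1 hex-5-enal; 2 2-methylbut-2-ene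
Product: 3 6-methylhept-5-enal
Conditions: Grubbs II (2 mol%), 2 (neat, 20 equiv), 40 °C, sealed tube
Reagents that add atoms: none
Why: Olefin cross-metathesis of a terminal alkene with excess 2-methylbut-2-ene gives the prenyl-type trisubstituted alkene, tolerates the aldehyde and creates no stereocentre.

**Step 2**
Reactants: 4 methyl furan-2-carboxylate; 5 (diacetoxyiodo)mesitylene
Product: 6 [5-(methoxycarbonyl)furan-2-yl](2,4,6-trimethylphenyl)iodonium trifluoromethanesulfonate
Conditions: TfOH (1.1 equiv), CH2Cl2, −30 °C → rt; Et2O trituration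
Reagents that add atoms: trifluoromethanesulfonic acid, OS(=O)(=O)C(F)(F)F
Why: Electrophilic aromatic substitution by the TfOH-activated aryl-λ3-iodane (standard diaryliodonium synthesis) takes place at the free α-position C5 of the furoate, whose ester group also stabilises the salt, and no stereocentre is formed.

**Step 3**
Reactants: 3 6-methylhept-5-enal (2 equiv); 6 [5-(methoxycarbonyl)furan-2-yl](2,4,6-trimethylphenyl)iodonium trifluoromethanesulfonate
Product: 7 methyl 5-[(2R)-6-methyl-1-oxohept-5-en-2-yl]furan-2-carboxylate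
Conditions: CuBr (10 mol%), (2S,5S)-5-benzyl-2-tert-butyl-3-methylimidazolidin-4-one·TCA (10 mol%), NaHCO3 (1.1 equiv), toluene/Et2O 2:1, 23 °C; used at once
Reagents that add atoms: none
Why: Dual Cu(I)/chiral-amine catalysis (enantioselective aldehyde α-arylation with diaryliodonium salts) arylates the E-enamine of 3 with the Cu(III)–furyl species on the face away from the benzyl group, mesityl being the non-transferred dummy ligand, which sets the (R) α-centre, and the hindered catalyst does not re-enaminise the α-aryl aldehyde.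

**Step 4**
Reactants: 7 methyl 5-[(2R)-6-methyl-1-oxohept-5-en-2-yl]furan-2-carboxylate
Product: 9 (1S,2S,5R)-2-[5-(hydroxymethyl)furan-2-yl]-5-(prop-1-en-2-yl)cyclopentan-1-ol, via hydroxy ester 8 (not isolated)
Conditions: Me2AlCl (2.2 equiv), CH2Cl2, −78 °C, 1 h; then DIBAL-H (4 equiv), −78 → 0 °C; aq Rochelle salt
Reagents that add atoms: none
Why: The type I intramolecular carbonyl-ene reaction runs through a closed, cis-fused six-membered transition state that places OH and isopropenyl cis while the α-furyl group sits pseudo-equatorial and trans to the Al-bound oxygen, so the α-centre dictates the two new centres, and DIBAL-H added to the same flask reduces the furoate ester to the furfuryl alcohol.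

**Step 5**
Reactants: 9 (1S,2S,5R)-2-[5-(hydroxymethyl)furan-2-yl]-5-(prop-1-en-2-yl)cyclopentan-1-ol
Product: 11 (6R)-6-[(1S,2S,3R)-2-hydroxy-3-(prop-1-en-2-yl)cyclopentyl]-2H-pyran-3(6H)-one, via pyranone hemiketal 10 (not isolated)
Conditions: O2, visible light, rose bengal (1 mol%), MeOH, 0 °C; Me2S (2 equiv), rt; evaporate; then Et3SiH (3 equiv), TFA (10 equiv), CH2Cl2, −40 °C
Reagents that add atoms: dioxygen, O=O
Why: In this Achmatowicz rearrangement singlet oxygen adds [4+2] to the 2,5-disubstituted furan (about 10^4 times faster than its ene reaction with the isopropenyl group), peroxide reduction and closure of the enedione by the CH2OH group give the hemiketal, and Kishi-type ionic hydrogenation then delivers hydride to the planar cyclic oxocarbenium anti to the carbinol-bearing carbon of the cyclopentyl group, where Felkin–Anh 1,2-induction and the Evans polar 1,3-model reinforce each other, which sets C6 as (R).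

**Step 6**
Reactants: 11 (6R)-6-[(1S,2S,3R)-2-hydroxy-3-(prop-1-en-2-yl)cyclopentyl]-2H-pyran-3(6H)-one
Product: 12 (6R)-6-[(1S,2S,3R)-2-hydroxy-3-(prop-1-en-2-yl)cyclopentyl]oxan-3-one
Conditions: [(Ph3P)CuH]6 (0.4 equiv), H2O (2 equiv), degassed THF/benzene, rt
Reagents that add atoms: none
Why: In the Stryker conjugate reduction Cu–H adds hydride only to the enone β-carbon and water protonates the copper enolate, which leaves the isolated 1,1-disubstituted alkene, the free alcohol and all stereocentres untouched.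

**Step 7**
Reactants: 12 (6R)-6-[(1S,2S,3R)-2-hydroxy-3-(prop-1-en-2-yl)cyclopentyl]oxan-3-one (2.3 equiv); 13 butane-1,4-diylbis(triphenylphosphonium) dibromide
Product: 15 testudinariol A, via bis-ylide 14 (not isolated)
Conditions: 13, KHMDS (2.05 equiv), THF, 0 °C; then 12, −78 °C → rt
Reagents that add atoms: none
Why: A two-directional Wittig olefination with the salt-free non-stabilised bis-ylide exploits the alkoxy-directed selectivity of α-alkoxy ketones (Still-type Z-selective Wittig), which puts the new chain cis to the ring OCH2 carbon and so sets both Z alkenes, while the free secondary OH is tolerated because alkoxide/phosphonium proton exchange regenerates ylide and homochiral pairing of two halves upgrades the ee of the C2-symmetric product (Horeau effect).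

**Compound list**
1 | hex-5-enal | C=CCCCC=O | starting material
2 | 2-methylbut-2-ene | CC=C(C)C | starting material
3 | 6-methylhept-5-enal | CC(C)=CCCCC=O | intermediate
4 | methyl furan-2-carboxylate | COC(=O)c1ccco1 | starting material
5 | (diacetoxyiodo)mesitylene | CC(=O)OI(OC(C)=O)c1c(C)cc(C)cc1C | starting material
6 | [5-(methoxycarbonyl)furan-2-yl](2,4,6-trimethylphenyl)iodonium trifluoromethanesulfonate | COC(=O)c1ccc(o1)[I+]c1c(C)cc(C)cc1C.[O-]S(=O)(=O)C(F)(F)F | intermediate
7 | methyl 5-[(2R)-6-methyl-1-oxohept-5-en-2-yl]furan-2-carboxylate | O=C[C@H](CCC=C(C)C)c1ccc(C(=O)OC)o1 | intermediate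
8 | methyl 5-[(1S,2S,3R)-2-hydroxy-3-(prop-1-en-2-yl)cyclopentyl]furan-2-carboxylate | C=C(C)[C@H]1CC[C@H](c2ccc(C(=O)OC)o2)[C@H]1O | intermediate
9 | (1S,2S,5R)-2-[5-(hydroxymethyl)furan-2-yl]-5-(prop-1-en-2-yl)cyclopentan-1-ol | C=C(C)[C@H]1CC[C@H](c2ccc(CO)o2)[C@H]1O | intermediate
10 | 6-hydroxy-6-[(1S,2S,3R)-2-hydroxy-3-(prop-1-en-2-yl)cyclopentyl]-2H-pyran-3(6H)-one (anomer mixture) | C=C(C)[C@H]1CC[C@H](C2(O)C=CC(=O)CO2)[C@H]1O | intermediate
11 | (6R)-6-[(1S,2S,3R)-2-hydroxy-3-(prop-1-en-2-yl)cyclopentyl]-2H-pyran-3(6H)-one | C=C(C)[C@H]1CC[C@H]([C@H]2C=CC(=O)CO2)[C@H]1O | intermediate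
12 | (6R)-6-[(1S,2S,3R)-2-hydroxy-3-(prop-1-en-2-yl)cyclopentyl]oxan-3-one | C=C(C)[C@H]1CC[C@H]([C@H]2CCC(=O)CO2)[C@H]1O | intermediate
13 | butane-1,4-diylbis(triphenylphosphonium) dibromide | [Br-].[Br-].c1ccc(cc1)[P+](CCCC[P+](c1ccccc1)(c1ccccc1)c1ccccc1)(c1ccccc1)c1ccccc1 | starting material
14 | butane-1,4-diylidenebis(triphenyl-λ5-phosphane) (bis-ylide) | c1ccc(cc1)P(=CCCC=P(c1ccccc1)(c1ccccc1)c1ccccc1)(c1ccccc1)c1ccccc1 | intermediate
15 | testudinariol A, (1S,2S,5R)-2-[(2R,5Z)-5-{(4Z)-4-[(6R)-6-[(1S,2S,3R)-2-hydroxy-3-(prop-1-en-2-yl)cyclopentyl]oxan-3-ylidene]butylidene}oxan-2-yl]-5-(prop-1-en-2-yl)cyclopentan-1-ol | C=C(C)[C@H]1CC[C@H]([C@H]2CC/C(=C/CC/C=C3/CC[C@H]([C@H]4CC[C@H](C(=C)C)[C@@H]4O)OC3)CO2)[C@H]1O | target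

**Step count**
Total: 7 steps. Longest linear sequence: 6 steps (1 → 3 → 7 → 9 → 11 → 12 → 15, i.e. steps 1, 3, 4, 5, 6, 7); step 2 is the only side branch.

**Three steps most likely to fail, with fallbacks**

Step 3 (furyl transfer from the iodonium salt, ee, and the configurational lability of the α-furyl aldehyde). The fallback sets out from 3 and 6 and comes back at 7, carrying the new centre through a more robust imide.
- Aldehyde 3 is oxidised (NaClO2, NaH2PO4, 2-methylbut-2-ene, t-BuOH/H2O) to 6-methylhept-5-enoic acid F1.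
- The acid is coupled (PivCl, Et3N; then oxazolidin-2-one, LiCl) to 3-(6-methylhept-5-enoyl)-1,3-oxazolidin-2-one F2.
- Soft enolisation (TMSOTf, Et3N) gives 3-[(1Z)-6-methyl-1-(trimethylsilyloxy)hepta-1,5-dien-1-yl]-1,3-oxazolidin-2-one F3.
- F3 is arylated with 6 under Cu(I)/bis(oxazoline) catalysis (the Ph-box antipode that gives the R product) to methyl 5-[(2R)-6-methyl-1-oxo-1-(2-oxo-1,3-oxazolidin-3-yl)hept-5-en-2-yl]furan-2-carboxylate F4, which can be recrystallised to raise the ee.
- NaBH4 in THF/H2O reduces the imide selectively to methyl 5-[(2S)-1-hydroxy-6-methylhept-5-en-2-yl]furan-2-carboxylate F5, and Dess–Martin oxidation at 0 °C returns 7 immediately before the ene step.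

Step 5 (facial selectivity of hydride delivery at C6; also possible epimerisation through the enol ether and acid sensitivity of the isopropenyl group). The fallback sets out from 8, isolated by quenching the ene reaction before DIBAL-H is added, and comes back at 11. It replaces the free hydroxyl by a very large silyl ether so that the carbinol-bearing branch is unambiguously the large Felkin substituent.
- TIPSOTf/2,6-lutidine gives methyl 5-[(1S,2S,3R)-3-(prop-1-en-2-yl)-2-{[tri(propan-2-yl)silyl]oxy}cyclopentyl]furan-2-carboxylate F6.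
- DIBAL-H gives {5-[(1S,2S,3R)-3-(prop-1-en-2-yl)-2-{[tri(propan-2-yl)silyl]oxy}cyclopentyl]furan-2-yl}methanol F7.
- Photooxygenation and Me2S give 6-hydroxy-6-[(1S,2S,3R)-3-(prop-1-en-2-yl)-2-{[tri(propan-2-yl)silyl]oxy}cyclopentyl]-2H-pyran-3(6H)-one F8.
- Et3SiH/BF3·OEt2 at −78 °C gives (6R)-6-[(1R,2S,3R)-3-(prop-1-en-2-yl)-2-{[tri(propan-2-yl)silyl]oxy}cyclopentyl]-2H-pyran-3(6H)-one F9 (the 1R label is only a CIP priority change), and HF·pyridine returns 11.

Step 7 (Z,Z selectivity on a cyclic α-alkoxy ketone, bis-ylide efficiency, ketone enolisation). The fallback sets out from 12 and comes back at 15. It builds the diene one alkene at a time so that geometric isomers can be separated after the first olefination and no bis-ylide is needed.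
- Wittig reaction of 12 with the oxido-ylide from (4-hydroxybutyl)triphenylphosphonium bromide (2 equiv KHMDS) gives (1S,2S,5R)-2-[(2R,5Z)-5-(4-hydroxybutylidene)oxan-2-yl]-5-(prop-1-en-2-yl)cyclopentan-1-ol F10.
- I2/PPh3/imidazole at 0 °C converts only the primary alcohol into (1S,2S,5R)-2-[(2R,5Z)-5-(4-iodobutylidene)oxan-2-yl]-5-(prop-1-en-2-yl)cyclopentan-1-ol F11.
- PPh3 in MeCN at 80 °C gives {(4Z)-4-[(6R)-6-[(1S,2S,3R)-2-hydroxy-3-(prop-1-en-2-yl)cyclopentyl]oxan-3-ylidene]butyl}triphenylphosphonium iodide F12.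
- The ylide of F12 (KHMDS, THF) with a second equivalent of 12 gives 15.

**Further compounds**
F1 | step 3 | 6-methylhept-5-enoic acid | CC(C)=CCCCC(=O)O
F2 | step 3 | 3-(6-methylhept-5-enoyl)-1,3-oxazolidin-2-one | CC(C)=CCCCC(=O)N1CCOC1=O
F3 | step 3 | 3-[(1Z)-6-methyl-1-(trimethylsilyloxy)hepta-1,5-dien-1-yl]-1,3-oxazolidin-2-one | CC(C)=CCC/C=C(\O[Si](C)(C)C)N1CCOC1=O
F4 | step 3 | methyl 5-[(2R)-6-methyl-1-oxo-1-(2-oxo-1,3-oxazolidin-3-yl)hept-5-en-2-yl]furan-2-carboxylate | O=C(N1CCOC1=O)[C@H](CCC=C(C)C)c1ccc(C(=O)OC)o1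
F5 | step 3 | methyl 5-[(2S)-1-hydroxy-6-methylhept-5-en-2-yl]furan-2-carboxylate | OC[C@H](CCC=C(C)C)c1ccc(C(=O)OC)o1
F6 | step 5 | methyl 5-[(1S,2S,3R)-3-(prop-1-en-2-yl)-2-{[tri(propan-2-yl)silyl]oxy}cyclopentyl]furan-2-carboxylate | C=C(C)[C@H]1CC[C@H](c2ccc(C(=O)OC)o2)[C@H]1O[Si](C(C)C)(C(C)C)C(C)C
F7 | step 5 | {5-[(1S,2S,3R)-3-(prop-1-en-2-yl)-2-{[tri(propan-2-yl)silyl]oxy}cyclopentyl]furan-2-yl}methanol | C=C(C)[C@H]1CC[C@H](c2ccc(CO)o2)[C@H]1O[Si](C(C)C)(C(C)C)C(C)C
F8 | step 5 | 6-hydroxy-6-[(1S,2S,3R)-3-(prop-1-en-2-yl)-2-{[tri(propan-2-yl)silyl]oxy}cyclopentyl]-2H-pyran-3(6H)-one | C=C(C)[C@H]1CC[C@H](C2(O)C=CC(=O)CO2)[C@H]1O[Si](C(C)C)(C(C)C)C(C)C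
F9 | step 5 | (6R)-6-[(1R,2S,3R)-3-(prop-1-en-2-yl)-2-{[tri(propan-2-yl)silyl]oxy}cyclopentyl]-2H-pyran-3(6H)-one | C=C(C)[C@H]1CC[C@H]([C@H]2C=CC(=O)CO2)[C@H]1O[Si](C(C)C)(C(C)C)C(C)C
F10 | step 7 | (1S,2S,5R)-2-[(2R,5Z)-5-(4-hydroxybutylidene)oxan-2-yl]-5-(prop-1-en-2-yl)cyclopentan-1-ol | C=C(C)[C@H]1CC[C@H]([C@H]2CC/C(=C/CCCO)CO2)[C@H]1O
F11 | step 7 | (1S,2S,5R)-2-[(2R,5Z)-5-(4-iodobutylidene)oxan-2-yl]-5-(prop-1-en-2-yl)cyclopentan-1-ol | C=C(C)[C@H]1CC[C@H]([C@H]2CC/C(=C/CCCI)CO2)[C@H]1O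
F12 | step 7 | {(4Z)-4-[(6R)-6-[(1S,2S,3R)-2-hydroxy-3-(prop-1-en-2-yl)cyclopentyl]oxan-3-ylidene]butyl}triphenylphosphonium iodide | C=C(C)[C@H]1CC[C@H]([C@H]2CC/C(=C/CCC[P+](c3ccccc3)(c3ccccc3)c3ccccc3)CO2)[C@H]1O.[I-]
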